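The readings come from a simulation for an exercise, noise included.

The constants of this flask are not given, so the readings have to supply them.

| flask | Q | X | remark | time |
|---|---|---|---|---|
| Monday's | 23 mM | 23 mM | run made earlier |  |
| Tuesday's | 12 mM | 23 mM | run made earlier |  |
| Friday's | 17 mM | 23 mM | run made earlier |  |
| Sunday's | 23 mM | 46 mM | run made earlier |  |
| west | 23 mM | 23.0 mM | one stirred flow tank at steady state, fed with the mixture as stated, mean residence time 10 h |  |
| north | 23 mM (fed, over 10.0 h) | 23.0 mM | all but Q at the start; Q goes in evenly over 10.0 h, the run ends at 10 h | 10 h |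
| south-west | 23 mM | 23.0 mM | a closed flask charged with all of it at once and left for 10 h | 10 h |

- Monday's (time / h: Z / %, L / %): 0.333: 23.4, 0.6; 1.00: 36.4, 0.1; 1.50: 34.6, 2.8; 2.50: 33.0, 2.1; 4.00: 27.6, 0.9; 5.00: 22.4, 0; 6.00: 18.7, 2.3
- Tuesday's (time / h: Z / %, L / %): 0.833: 38.2, 0; 1.50: 42.6, 0; 2.50: 41.7, 1.5; 3.00: 40.8, 1.9; 4.00: 35.2, 2.0; 5.00: 32.8, 1.4; 6.00: 29.8, 2.2
- Friday's (time / h: Z / %, L / %): 0.333: 24.0, 1.5; 1.00: 39.1, 0.9; 1.50: 40.1, 1.9; 2.50: 38.4, 2.6; 4.00: 32.1, 1.9; 5.00: 26.0, 1.6; 6.00: 23.7, 2.6
- Sunday's (time / h: Z / %, L / %): 0.500: 28.7, 0; 0.833: 34.2, 2.2; 1.50: 38.1, 2.2; 3.00: 31.3, 3.9; 6.00: 20.0, 1.4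

(each reading ± 1 percentage point)

- percent here means Q units held: one G counts as two
- the stated concentrations are those of everything mixed, before any reaction; amounts are the same in each set-up
- candidate steps: Q + Z -> G; Q <-> Z; J + X -> D; Q <-> J; J -> L
- the feed brings no volume worth counting
- the earlier runs were made in a closed, stirred flask

* the set-up with the highest share of Z in all that became Z or L or G, at the outlet or at the end ("none" if the first two lie within 2 percentage points) (west / north / south-west / none)
* share of Z in all that became Z or L or G, at the outlet or at the end, west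
* share of Z in all that became Z or L or G, at the outlet or at the end, north
* share of Z in all that became Z or L or G, at the outlet or at the end, south-west

Past its peak, the reciprocal of the Z fraction climbs steadily, which is how a loss by Q + Z → G looks when Q and Z stay in step. Monday's climbs 0.662 h⁻¹, and Tuesday's, on 12 mM of Q, climbs 0.274 h⁻¹. Sunday's run, with doubled X, reads 20.0% of Z at 6.00 h against Monday's 18.7%, so X stays out of the reckoning. Tuesday's line, run back to zero, reads 58.3% of what is still Q or Z as Z, a figure that carries the scatter of the readings.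

The square root of the product of that part, Monday's climb and the 10.0 h that each set-up has (dosing, residence or holding time) gives B = 1.97, the run measured in the time at which supply and second-order loss balance; its square is a second-order Damköhler number.

My reckoning reads off B the part of the charge still Q or Z, and Z is 58.3% of that part. South-west keeps the reciprocal of one plus B squared, 20.6%. North keeps tanh(B)/B, 48.9%. West keeps the root of one minus z, over B: starting from 50.9%, then 35.7%, then 40.8%.

The shares are 13.1%, 35.8% for north, the highest, and 28.7% for west.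

Is one number enough? Friday's run, unused so far, is reckoned at 21.5% of Z at its last reading and reads 23.7%, a gap of 2.2 percentage points.

The forecast gives 28% for west, 38% for north and 16% for south-west, so north: “Keeping Q low favours Z, so slow feeding should win.”

The flasks give 25.7%, 34.2% and 14.5%, so north.

    Q + Z → G (k = 0.00960 M⁻¹ s⁻¹)
    Q ⇌ Z (K = 1.70, k = 2.70 × 10⁻⁴ s⁻¹)
    J + X → D (k = 0.00780 M⁻¹ s⁻¹)
    Q ⇌ J (K = 18.0, k = 4.70 × 10⁻⁶ s⁻¹)
    J → L (k = 6.80 × 10⁻⁴ s⁻¹)

In north, Q and Z relax with a half-life of 0.449 h, shorter than the run. B put Z there at 28.5%; the flask holds 26.8%. With 5.8 mM of Q in the same fed flask, B falls to 0.987, which gives Z at 44.7% and a share of 65.7%. The computed flask holds 43.3% of Z, with a share of 63.5%.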